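**Strategy.** The side chain (C1' on quinone carbon C3, C32' at the tail) is cut at the C9'–C10' single bond, the junction between the only saturated isoprene unit (C5'–C8', carrying the C7' stereocentre) and the (E)-C10'=C11' alkene, far from the naphthoquinone ring. The key step exploits that C9' is then a plain primary carbon: 9-BBN hydroboration of a terminal C8'=C9' vinyl group and B-alkyl Suzuki–Miyaura coupling with a C29 (E)-alkenyl iodide join the halves in one operation with retention of alkene geometry. The precursor is a (7R)-nona-2,8-dienyl-1,4-dimethoxynaphthalene from (R)-citronellene; the quinone, masked as dimethyl ether, is released last.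

Key step: step 13

Remark on the chemistry: C7' of the target is (R), which maps onto (R)-β-citronellene without any change at the stereocentre. (2E,6E,10E)-Geranylgeraniol and (R)-β-citronellene are taken as commercial single isomers. The quinone is carried as its dimethyl ether because boranes and zerovalent palladium do not tolerate a free naphthoquinone.

**Left fragment (C29 alkenyl iodide)**

Step 1
Reactants: 1 (2E,6E,10E)-geranylgeraniol
Product: 2 (2E,6E,10E)-1-bromo-3,7,11,15-tetramethylhexadeca-2,6,10,14-tetraene (geranylgeranyl bromide)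
Conditions: PBr3 (0.4 equiv), Et2O, 0 °C
Reagents that add atoms: phosphorus tribromide, BrP(Br)Br
Why: SN2 bromination of the primary allylic alcohol through its phosphite ester at low temperature should leave the (2E) alkene in place.

Step 2
Reactants: 2 geranylgeranyl bromide
Product: 3 (5E,9E,13E)-6,10,14,18-tetramethylnonadeca-5,9,13,17-tetraen-1-yne
Conditions: HC≡CCH2Br, n-BuLi (2 equiv), TMEDA, Et2O/hexane, −78 °C; then 2, −78 °C → rt; H2O
Reagents that add atoms: propargyl bromide, BrCC#C
Why: 1,3-dilithiopropyne, made in the flask by bromine–lithium exchange and deprotonation, should alkylate the primary allylic bromide at its sp3 carbanion (SN2 propargylation, no allylic transposition) and give the terminal 1,5-enyne directly.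

Step 3
Reactants: 3 the C23 enyne
Product: 6 (2E,6E,10E,14E)-3,7,11,15,19-pentamethylicosa-2,6,10,14,18-pentaen-1-ol (geranylfarnesol), via alkenyldimethylalane 4 (not isolated), via lithium alkenyl(butyl)dimethylaluminate 5 (not isolated)
Conditions: Me3Al, Cp2ZrCl2 (25 mol %), ClCH2CH2Cl, rt; volatiles removed; n-BuLi, THF/hexane, −78 → 0 °C; (CH2O)n, rt; aqueous work-up
Reagents that add atoms: trimethylaluminium, C[Al](C)C; paraformaldehyde (as formaldehyde), C=O
Why: Negishi zirconium-catalysed methylalumination adds methyl and aluminium syn across the terminal alkyne with aluminium on the terminal carbon, and hydroxymethylation of the derived aluminate proceeds with retention, so the new alkene should be (2E).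

Step 4
Reactants: 6 geranylfarnesol
Product: 7 (2E,6E,10E,14E)-1-bromo-3,7,11,15,19-pentamethylicosa-2,6,10,14,18-pentaene (geranylfarnesyl bromide)
Conditions: PBr3 (0.4 equiv), Et2O, 0 °C
Reagents that add atoms: phosphorus tribromide, BrP(Br)Br
Why: The same SN2 bromination of a primary allylic alcohol as in step 1 should proceed without loss of alkene geometry.

Step 5
Reactants: 7 geranylfarnesyl bromide
Product: 8 (5E,9E,13E,17E)-6,10,14,18,22-pentamethyltricosa-5,9,13,17,21-pentaen-1-yne
Conditions: HC≡CCH2Br, n-BuLi (2 equiv), TMEDA, Et2O/hexane, −78 °C; then 7, −78 °C → rt; H2O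
Reagents that add atoms: propargyl bromide, BrCC#C
Why: SN2 propargylation of the allylic bromide with 1,3-dilithiopropyne, as in step 2, should give the terminal alkyne that carries C10' and C11'.

Step 6
Reactants: 8 the C28 enyne
Product: 10 (1E,5E,9E,13E,17E)-1-iodo-2,6,10,14,18,22-hexamethyltricosa-1,5,9,13,17,21-hexaene, via alkenyldimethylalane 9 (not isolated)
Conditions: Me3Al, Cp2ZrCl2 (25 mol %), ClCH2CH2Cl, rt; then I2, THF, −30 → 0 °C
Reagents that add atoms: trimethylaluminium, C[Al](C)C; iodine, II
Why: Negishi syn methylalumination of the terminal alkyne followed by iododealumination with retention should give the (E)-1-iodo-2-methylalkene, while the isolated trisubstituted alkenes do not react.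

**Arene building block**

Step 7
Reactants: 11 menadione (2-methylnaphthalene-1,4-dione)
Product: 13 1,4-dimethoxy-2-methylnaphthalene, via menadiol 12 (not isolated)
Conditions: Na2S2O4, Bu4NBr (cat.), THF/H2O, rt; then aq. KOH, Me2SO4, 0 °C → rt, under N2
Reagents that add atoms: dimethyl sulfate, COS(=O)(=O)OC
Why: Dithionite reduction of the quinone and Williamson O-methylation of the hydroquinone in the same flask under phase transfer avoid handling the air-sensitive menadiol.

Step 8
Reactants: 13 1,4-dimethoxy-2-methylnaphthalene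
Product: 14 2-(chloromethyl)-1,4-dimethoxy-3-methylnaphthalene
Conditions: (CH2O)n, conc. HCl, HCl (g), AcOH, rt
Reagents that add atoms: paraformaldehyde (as formaldehyde), C=O; hydrogen chloride, Cl
Why: Blanc chloromethylation should occur at the only unsubstituted position of the electron-rich dioxygenated ring.

**Right fragment**

Step 9
Reactants: 15 (R)-β-citronellene [(3R)-3,7-dimethylocta-1,6-diene]
Product: 17 (4R)-4-methylhex-5-en-1-ol, via (4R)-4-methylhex-5-enal 16 (not isolated)
Conditions: O3, CH2Cl2/MeOH, −78 °C, Sudan Red 7B end point; then NaBH4, −78 °C → rt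
Reagents that add atoms: ozone, [O-][O+]=O
Why: Electrophilic ozone should cleave the electron-rich trisubstituted alkene before the monosubstituted vinyl group (chemoselective ozonolysis with a dye end point, reductive work-up), and the stereocentre is not adjacent to the carbonyl group and is not touched.

Step 10
Reactants: 17 (4R)-4-methylhex-5-en-1-ol
Product: 18 (4R)-4-methylhex-5-en-1-yl 4-methylbenzenesulfonate
Conditions: TsCl, Et3N, DMAP (cat.), CH2Cl2, 0 °C → rt
Reagents that add atoms: 4-toluenesulfonyl chloride, Cc1ccc(cc1)S(Cl)(=O)=O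
Why: Sulfonylation of the primary alcohol gives a non-volatile SN2 electrophile.

Step 11
Reactants: 18 the tosylate
Product: 19 (6R)-6-methyloct-7-en-1-yne
Conditions: LiC≡CH·H2NCH2CH2NH2, DMSO, 10 °C → rt
Reagents that add atoms: lithium acetylide ethylenediamine complex, [Li]C#C.NCCN
Why: SN2 displacement of a primary tosylate by acetylide in DMSO (acetylide alkylation) installs C2' and C3' as a terminal alkyne.

Step 12
Reactants: 19 (6R)-6-methyloct-7-en-1-yne; 14 2-(chloromethyl)-1,4-dimethoxy-3-methylnaphthalene
Product: 21 2-[(2E,7R)-3,7-dimethylnona-2,8-dien-1-yl]-1,4-dimethoxy-3-methylnaphthalene, via alkenyldimethylalane 20 (not isolated)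
Conditions: Me3Al, Cp2ZrCl2 (25 mol %), ClCH2CH2Cl, 0 °C → rt; volatiles removed; then 14, NiCl2(PPh3)2 (5 mol %) reduced with n-BuLi (10 mol %) to zerovalent nickel, THF, rt
Reagents that add atoms: trimethylaluminium, C[Al](C)C
Why: Negishi methylalumination of the terminal alkyne should be much faster than carbometalation of the α-branched vinyl group, and the (E)-alkenylalane then couples with the benzylic chloride under zerovalent nickel catalysis (oxidative addition, transmetalation, reductive elimination) with retention, which sets the (2E) alkene.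

**Fragment union and end game**

Step 13
Reactants: 21 the right fragment; 10 the C29 (E)-alkenyl iodide
Product: 23 2-[(2E,7R,10E,14E,18E,22E,26E)-3,7,11,15,19,23,27,31-octamethyldotriaconta-2,10,14,18,22,26,30-heptaen-1-yl]-1,4-dimethoxy-3-methylnaphthalene, via B-alkyl-9-borabicyclononane 22 (not isolated)
Conditions: 9-BBN dimer (1.2 equiv B–H), THF, 0 °C → rt; then aq. Cs2CO3, 10, PdCl2(dppf) (5 mol %; dppf = 1,1'-bis(diphenylphosphino)ferrocene), AsPh3, DMF/THF/H2O, rt
Reagents that add atoms: none
Why: 9-BBN adds anti-Markovnikov to the monosubstituted C8'=C9' vinyl group to give a primary B-alkyl borane; its hydroxyborate transmetalates to the alkenylpalladium iodide formed by oxidative addition of 10 to zerovalent palladium, and reductive elimination forms the C9'–C10' bond. The closest known reaction type is the one-pot hydroboration/B-alkyl Suzuki–Miyaura coupling of alkenyl iodides. No ring is closed and no stereocentre is made; C7' is a spectator and the (E) geometry at C10'=C11' is carried over from the iodide with retention. The step needs chemoselective hydroboration of the terminal alkene in the presence of the trisubstituted C2'=C3' alkene, which the steric demand of 9-BBN should secure, and excess borane is destroyed by the aqueous base before the polyene 10 is added. It also needs reductive elimination to outrun β-hydride elimination of the alkylpalladium species, which the wide bite angle of dppf together with AsPh3 should secure.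

Step 14
Reactants: 23 the menaquinol dimethyl ether
Product: 24 2-methyl-3-[(2E,7R,10E,14E,18E,22E,26E)-3,7,11,15,19,23,27,31-octamethyldotriaconta-2,10,14,18,22,26,30-heptaen-1-yl]naphthalene-1,4-dione (target)
Conditions: (NH4)2Ce(NO3)6 (2.5 equiv), MeCN/CH2Cl2/H2O, 0 °C, short reaction time
Reagents that add atoms: water, O
Why: Oxidative demethylation by tetravalent cerium (two one-electron oxidations of the electron-rich arene, ipso attack of water, loss of methanol) should give the quinone, while the isolated alkenes and C7' are not affected under brief, cold conditions.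

**Compound list**

1 | (2E,6E,10E)-geranylgeraniol | CC(C)=CCC/C(C)=C/CC/C(C)=C/CC/C(C)=C/CO | starting material
2 | (2E,6E,10E)-geranylgeranyl bromide | CC(C)=CCC/C(C)=C/CC/C(C)=C/CC/C(C)=C/CBr | intermediate
3 | (5E,9E,13E)-6,10,14,18-tetramethylnonadeca-5,9,13,17-tetraen-1-yne | CC(C)=CCC/C(C)=C/CC/C(C)=C/CC/C(C)=C/CCC#C | intermediate
4 | dimethyl[(1E,5E,9E,13E)-2,6,10,14,18-pentamethylnonadeca-1,5,9,13,17-pentaen-1-yl]alane | CC(C)=CCC/C(C)=C/CC/C(C)=C/CC/C(C)=C/CC/C(C)=C/[Al](C)C | intermediate (not isolated)
5 | lithium butyl(dimethyl)[(1E,5E,9E,13E)-2,6,10,14,18-pentamethylnonadeca-1,5,9,13,17-pentaen-1-yl]aluminate | CC(C)=CCC/C(C)=C/CC/C(C)=C/CC/C(C)=C/CC/C(C)=C/[Al-](C)(C)CCCC.[Li+] | intermediate (not isolated)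
6 | (2E,6E,10E,14E)-geranylfarnesol | CC(C)=CCC/C(C)=C/CC/C(C)=C/CC/C(C)=C/CC/C(C)=C/CO | intermediate
7 | (2E,6E,10E,14E)-geranylfarnesyl bromide | CC(C)=CCC/C(C)=C/CC/C(C)=C/CC/C(C)=C/CC/C(C)=C/CBr | intermediate
8 | (5E,9E,13E,17E)-6,10,14,18,22-pentamethyltricosa-5,9,13,17,21-pentaen-1-yne | CC(C)=CCC/C(C)=C/CC/C(C)=C/CC/C(C)=C/CC/C(C)=C/CCC#C | intermediate
9 | dimethyl[(1E,5E,9E,13E,17E)-2,6,10,14,18,22-hexamethyltricosa-1,5,9,13,17,21-hexaen-1-yl]alane | CC(C)=CCC/C(C)=C/CC/C(C)=C/CC/C(C)=C/CC/C(C)=C/CC/C(C)=C/[Al](C)C | intermediate (not isolated)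
10 | (1E,5E,9E,13E,17E)-1-iodo-2,6,10,14,18,22-hexamethyltricosa-1,5,9,13,17,21-hexaene | CC(C)=CCC/C(C)=C/CC/C(C)=C/CC/C(C)=C/CC/C(C)=C/CC/C(C)=C/I | intermediate
11 | menadione | CC1=CC(=O)c2ccccc2C1=O | starting material
12 | menadiol (2-methylnaphthalene-1,4-diol) | Cc1cc(O)c2ccccc2c1O | intermediate (not isolated)
13 | 1,4-dimethoxy-2-methylnaphthalene | COc1cc(C)c(OC)c2ccccc12 | intermediate
14 | 2-(chloromethyl)-1,4-dimethoxy-3-methylnaphthalene | COc1c(C)c(CCl)c(OC)c2ccccc12 | intermediate
15 | (R)-β-citronellene | C=C[C@H](C)CCC=C(C)C | starting material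
16 | (4R)-4-methylhex-5-enal | C=C[C@H](C)CCC=O | intermediate (not isolated)
17 | (4R)-4-methylhex-5-en-1-ol | C=C[C@H](C)CCCO | intermediate
18 | (4R)-4-methylhex-5-en-1-yl 4-methylbenzenesulfonate | C=C[C@H](C)CCCOS(=O)(=O)c1ccc(C)cc1 | intermediate
19 | (6R)-6-methyloct-7-en-1-yne | C=C[C@H](C)CCCC#C | intermediate
20 | dimethyl[(1E,6R)-2,6-dimethylocta-1,7-dien-1-yl]alane | C=C[C@H](C)CCC/C(C)=C/[Al](C)C | intermediate (not isolated)
21 | 2-[(2E,7R)-3,7-dimethylnona-2,8-dien-1-yl]-1,4-dimethoxy-3-methylnaphthalene | COc1c(C)c(C/C=C(\C)CCC[C@@H](C)C=C)c(OC)c2ccccc12 | intermediate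
22 | 9-[(3S,7E)-9-(1,4-dimethoxy-3-methylnaphthalen-2-yl)-3,7-dimethylnon-7-en-1-yl]-9-borabicyclo[3.3.1]nonane (same spatial arrangement as in 21; the descriptor changes by priority only) | COc1c(C)c(C/C=C(\C)CCC[C@@H](C)CCB3C4CCCC3CCC4)c(OC)c2ccccc12 | intermediate (not isolated)
23 | 2-[(2E,7R,10E,14E,18E,22E,26E)-3,7,11,15,19,23,27,31-octamethyldotriaconta-2,10,14,18,22,26,30-heptaen-1-yl]-1,4-dimethoxy-3-methylnaphthalene | CC(C)=CCC/C(C)=C/CC/C(C)=C/CC/C(C)=C/CC/C(C)=C/CC/C(C)=C/CC[C@H](C)CCC/C(C)=C/Cc1c(C)c(OC)c2ccccc2c1OC | intermediate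
24 | 2-methyl-3-[(2E,7R,10E,14E,18E,22E,26E)-3,7,11,15,19,23,27,31-octamethyldotriaconta-2,10,14,18,22,26,30-heptaen-1-yl]naphthalene-1,4-dione | CC(C)=CCC/C(C)=C/CC/C(C)=C/CC/C(C)=C/CC/C(C)=C/CC/C(C)=C/CC[C@H](C)CCC/C(C)=C/CC1=C(C)C(=O)c2ccccc2C1=O | target

**Count and risks**

Total step count: 14. Longest linear sequence: 8 steps (steps 1–6, then 13 and 14).

Steps most likely to fail:

1. Step 13 (key coupling). The risk is slow boron-to-palladium transmetalation, so that β-hydride elimination or protodeboronation of the alkyl partner competes, and partial hydroboration of the trisubstituted alkene. The fallback sets out from 21 and comes back at 23. The borane 22 is oxidised (NaOH, H2O2) to (3R,7E)-9-(1,4-dimethoxy-3-methylnaphthalen-2-yl)-3,7-dimethylnon-7-en-1-ol F1. An Appel-type iodination (I2, PPh3, imidazole) gives 2-[(2E,7R)-9-iodo-3,7-dimethylnon-2-en-1-yl]-1,4-dimethoxy-3-methylnaphthalene F2. Zinc insertion (Zn dust, LiCl, THF) gives [(3R,7E)-9-(1,4-dimethoxy-3-methylnaphthalen-2-yl)-3,7-dimethylnon-7-en-1-yl]zinc iodide F3. A Negishi alkyl–alkenyl coupling of F3 with 10 (PdCl2(dppf), THF) then gives 23.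

2. Step 12 (carboalumination and nickel coupling). The risk is competing carbometalation or isomerisation of the terminal vinyl group during methylalumination, and methyl transfer from aluminium to the benzylic chloride in the nickel step. The fallback sets out from 19 and 13 and comes back at 21. Alkyne 19 is deprotonated (n-BuLi) and hydroxymethylated with (CH2O)n to (7R)-7-methylnon-8-en-2-yn-1-ol F4. Hydroxyl-directed trans-hydroalumination with NaAlH2(OCH2CH2OCH3)2 and iodination give (2Z,7R)-3-iodo-7-methylnona-2,8-dien-1-ol F5. Me2CuLi replaces iodine by methyl with retention to give (2E,7R)-3,7-dimethylnona-2,8-dien-1-ol F6, and PBr3 converts it to (3R,7E)-9-bromo-3,7-dimethylnona-1,7-diene F7. In parallel 13 is brominated (Br2, CH2Cl2) to 2-bromo-1,4-dimethoxy-3-methylnaphthalene F8 and turned with Mg into (1,4-dimethoxy-3-methylnaphthalen-2-yl)magnesium bromide F9. CuI-catalysed SN2 allylation of F9 with F7 gives 21.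

3. Step 9 (selective ozonolysis). The risk is incomplete discrimination between the two alkenes, with over-oxidation of the vinyl group. The fallback sets out from 15 and comes back at 17. mCPBA (1 equiv, CH2Cl2, 0 °C) epoxidises only the trisubstituted alkene to 2,2-dimethyl-3-[(3R)-3-methylpent-4-en-1-yl]oxirane F10 (a mixture of epimers at the oxirane carbon, which does not matter). H5IO6 (THF/H2O) cleaves F10 to aldehyde 16, here isolated, and NaBH4 reduces it to 17.

Further compounds
F1 | step 13 | (3R,7E)-9-(1,4-dimethoxy-3-methylnaphthalen-2-yl)-3,7-dimethylnon-7-en-1-ol | COc1c(C)c(C/C=C(\C)CCC[C@@H](C)CCO)c(OC)c2ccccc12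
F2 | step 13 | 2-[(2E,7R)-9-iodo-3,7-dimethylnon-2-en-1-yl]-1,4-dimethoxy-3-methylnaphthalene | COc1c(C)c(C/C=C(\C)CCC[C@@H](C)CCI)c(OC)c2ccccc12
F3 | step 13 | [(3R,7E)-9-(1,4-dimethoxy-3-methylnaphthalen-2-yl)-3,7-dimethylnon-7-en-1-yl]zinc iodide | COc1c(C)c(C/C=C(\C)CCC[C@@H](C)CC[Zn]I)c(OC)c2ccccc12
F4 | step 12 | (7R)-7-methylnon-8-en-2-yn-1-ol | C=C[C@H](C)CCCC#CCO
F5 | step 12 | (2Z,7R)-3-iodo-7-methylnona-2,8-dien-1-ol | C=C[C@H](C)CCC/C(I)=C/CO
F6 | step 12 | (2E,7R)-3,7-dimethylnona-2,8-dien-1-ol | C=C[C@H](C)CCC/C(C)=C/CO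
F7 | step 12 | (3R,7E)-9-bromo-3,7-dimethylnona-1,7-diene | C=C[C@H](C)CCC/C(C)=C/CBr
F8 | step 12 | 2-bromo-1,4-dimethoxy-3-methylnaphthalene | COc1c(C)c(Br)c(OC)c2ccccc12
F9 | step 12 | (1,4-dimethoxy-3-methylnaphthalen-2-yl)magnesium bromide | COc1c(C)c([Mg]Br)c(OC)c2ccccc12
F10 | step 9 | 2,2-dimethyl-3-[(3R)-3-methylpent-4-en-1-yl]oxirane (epimers at the oxirane carbon) | C=C[C@H](C)CCC1OC1(C)C
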